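**Retrosynthetic overview**

- The plan rests on the hexasubstituted benzene ring, numbered C1 (CH2OH), C2 (Br), C3 (OMe), C4 (OH), C5 (Br), C6 (Br). The adjacent C2-Br/C3-OMe pair is read as 2-bromo-1,1-dimethoxyethene, and C4-C5-C6-C1 as carbons C3 to C6 of a 3-acyloxy-4,5-dibromo-6-(acyloxymethyl)-2-pyrone.
- Key disconnection: bonds C1-C2 and C3-C4, formed by an inverse-demand [4+2] cycloaddition of the pyrone with the bromoketene acetal. The bridged lactone then extrudes CO2 and the ketal loses methanol, so the arene appears with all six substituents in place.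
- Pyrone: galactaric acid, dehydrative cyclisation, reduction of the acid to CH2OH, acetate on the primary alcohol, bromination at C4 and C5, enol acetate. Acetal: bromoacetaldehyde dimethyl acetal, α-bromination, dehydrobromination.
- Ring order: the 2-pyrone ring is made first (step 1) and is sacrificed in step 8, where the benzene ring, the only ring of the target, is closed. Both acetates are removed last.

Key step: step 8

Assumption: the target has no stereocentre. The stereocentres of the transient intermediates 12 and 13 (racemic, 12 as a mixture of CHBr epimers) are destroyed in the step that forms them, so their SMILES carry no stereodescriptors.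

**Route**

Step 1
Reactants: 1 galactaric acid (mucic acid, meso)
Product: 3 3-hydroxy-2-oxo-2H-pyran-6-carboxylic acid, via sodium 3-acetoxy-2-oxo-2H-pyran-6-carboxylate 2 (not isolated)
Conditions: Ac2O, NaOAc, 100 °C; volatiles removed; then 6 M HCl aq, 50 °C
Reagents that add atoms: none
Why: Acetic anhydride peracetylates the aldaric acid, which lactonises to the six-membered ring and loses two molecules of acetic acid by β-elimination to give the 3-acetoxy-2-pyrone-6-carboxylate (dehydrative pyrone formation from an aldaric acid), and aqueous acid then cleaves the enol acetate again.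

Step 2
Reactants: 3 3-hydroxy-2-oxo-2H-pyran-6-carboxylic acid
Product: 4 3-hydroxy-6-(hydroxymethyl)-2H-pyran-2-one
Conditions: BH3·THF (3.5 equiv), THF, 0 to 23 °C; MeOH quench, co-evaporation
Reagents that add atoms: none
Why: Borane reduces a carboxylic acid through its acyloxyborane much faster than it attacks the conjugated pyrone lactone (chemoselective borane reduction of a carboxylic acid), while the enolic OH is only masked in the flask as a borate.

Step 3
Reactants: 4 3-hydroxy-6-(hydroxymethyl)-2H-pyran-2-one
Product: 5 (3-hydroxy-2-oxo-2H-pyran-6-yl)methyl acetate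
Conditions: vinyl acetate (3 equiv), immobilised Candida antarctica lipase B, THF, 35 °C
Reagents that add atoms: vinyl acetate, CC(=O)OC=C
Why: Lipase-catalysed transesterification acylates the aliphatic primary alcohol and leaves the acidic, phenol-like enolic OH free (enzymatic chemoselective acetylation), so the CH2O group is capped before bromination and cannot be lost as formaldehyde after ipso attack.

Step 4
Reactants: 5 (3-hydroxy-2-oxo-2H-pyran-6-yl)methyl acetate
Product: 7 (4,5-dibromo-3-hydroxy-2-oxo-2H-pyran-6-yl)methyl acetate, via 4-bromopyrone monoacetate 6 (not isolated)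
Conditions: Br2 (2.3 equiv), NaOAc, AcOH, 20 to 50 °C; Na2S2O3 aq
Reagents that add atoms: bromine, BrBr
Why: Electrophilic bromination of the hydroxypyrone should place the first bromine at C4, ortho to the free 3-OH, and the second at the only remaining ring CH, C5 (β-carbon of the ring enol-ester oxygen), by attack and acetate-assisted loss of HBr, while C6 is blocked by the acetoxymethyl group.

Step 5
Reactants: 7 (4,5-dibromo-3-hydroxy-2-oxo-2H-pyran-6-yl)methyl acetate
Product: 8 3-acetoxy-6-(acetoxymethyl)-4,5-dibromo-2H-pyran-2-one
Conditions: Ac2O (1.3 equiv), iPr2NEt, CH2Cl2, 0 °C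
Reagents that add atoms: acetic anhydride, CC(=O)OC(C)=O
Why: O-Acetylation of the acidic enol with a non-nucleophilic amine base, chosen so that no nucleophilic catalyst can displace the C4 bromide (a vinylogous acyl bromide); the acetate removes the proton that would destroy the ketene acetal and lowers the diene LUMO.

Step 6
Reactants: 9 2-bromo-1,1-dimethoxyethane (bromoacetaldehyde dimethyl acetal)
Product: 10 2,2-dibromo-1,1-dimethoxyethane
Conditions: Br2 (1.05 equiv), MeOH, 0 to 50 °C; NaHCO3; distillation
Reagents that add atoms: bromine, BrBr; methanol, CO (solvent, its methoxy groups exchange into the acetal)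
Why: Acid-catalysed α-bromination of an acetal through its enol ether, with the HBr of the first turnover as catalyst and methanol returning the bromo-oxocarbenium ion to the dimethyl acetal.

Step 7
Reactants: 10 2,2-dibromo-1,1-dimethoxyethane
Product: 11 2-bromo-1,1-dimethoxyethene (bromoketene dimethyl acetal)
Conditions: KOtBu (1.05 equiv), tBuOH, 80 °C; distillation under reduced pressure from base-washed glassware
Reagents that add atoms: none
Why: Base-induced 1,2-dehydrobromination of an α,α-dihalo acetal is the classical route to haloketene acetals; the product is kept strictly acid-free because ketene acetals hydrolyse and polymerise with traces of acid.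

Step 8
Reactants: 8 3-acetoxy-6-(acetoxymethyl)-4,5-dibromo-2H-pyran-2-one and 11 2-bromo-1,1-dimethoxyethene
Product: 14 4-acetoxy-2,5,6-tribromo-3-methoxybenzyl acetate, via bridged lactone 12 (not isolated), via cyclohexadiene ketal 13 (not isolated)
Conditions: 11 (3 equiv), PhMe, 110 °C, sealed tube
Reagents that add atoms: none
Why: Inverse-electron-demand Diels-Alder reaction of an electron-poor 2-pyrone with a ketene acetal, the established way of turning 2-pyrones and 1,1-dialkoxyethenes into alkoxyarenes, here applied to a new pair of partners. The nucleophilic CHBr carbon of 11 bonds to pyrone C6, the vinylogous acceptor terminus of the lactone, and the dimethoxy-substituted carbon is captured by the dienolate terminus C3, so the six-membered carbocycle is closed by a concerted but asynchronous intermolecular [4+2] cycloaddition that gives the 2-oxabicyclo[2.2.2]octenone 12. Cycloreversion of 12 expels CO2 and leaves cyclohexadiene 13, whose only ring hydrogen sits on the CHBr carbon next to the ketal carbon, so the ring can aromatise only by 1,2-loss of methanol and the bromine stays in place. The stereocentres of 12 and 13 are transient and vanish in the arene, so endo/exo and facial selectivity are of no consequence. The selectivity needed is regiochemical (CHBr carbon to the acetoxymethyl-bearing C6, ketal carbon to the acetoxy-bearing C3); it is secured by the polarisation of the pyrone by its lactone carbonyl, unopposed because C6 carries an acetoxymethyl group and not a second acceptor such as an ester. The two bromines and the 3-acetoxy group lower the diene LUMO towards the electron-rich acetal, and the excess of 11 compensates for its thermal and hydrolytic lability.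

Step 9
Reactants: 14 4-acetoxy-2,5,6-tribromo-3-methoxybenzyl acetate
Product: 15 (2,5,6-tribromo-4-hydroxy-3-methoxyphenyl)methanol (= 2,3,6-tribromo-4-hydroxy-5-methoxybenzyl alcohol, the target)
Conditions: iBu2AlH (5 equiv), CH2Cl2, −78 °C; KNaC4H4O6 aq, then pH 4
Reagents that add atoms: none
Why: Hydride reduction of both acetate carbonyls at low temperature releases the phenol and the benzylic alcohol as aluminium alkoxides without exposing a free para-phenoxide to a benzylic acetate (which under basic methanolysis could expel acetate to a quinone methide), and aryl bromides are inert to iBu2AlH at −78 °C.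

**Compound list**

1 | galactaric acid (mucic acid) | OC(=O)[C@H](O)[C@@H](O)[C@@H](O)[C@H](O)C(=O)O | starting material
2 | sodium 3-acetoxy-2-oxo-2H-pyran-6-carboxylate | CC(=O)OC1=CC=C(C(=O)[O-])OC1=O.[Na+] | intermediate
3 | 3-hydroxy-2-oxo-2H-pyran-6-carboxylic acid | OC(=O)C1=CC=C(O)C(=O)O1 | intermediate
4 | 3-hydroxy-6-(hydroxymethyl)-2H-pyran-2-one | OCC1=CC=C(O)C(=O)O1 | intermediate
5 | (3-hydroxy-2-oxo-2H-pyran-6-yl)methyl acetate | CC(=O)OCC1=CC=C(O)C(=O)O1 | intermediate
6 | (4-bromo-3-hydroxy-2-oxo-2H-pyran-6-yl)methyl acetate | CC(=O)OCC1=CC(Br)=C(O)C(=O)O1 | intermediate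
7 | (4,5-dibromo-3-hydroxy-2-oxo-2H-pyran-6-yl)methyl acetate | CC(=O)OCC1=C(Br)C(Br)=C(O)C(=O)O1 | intermediate
8 | 3-acetoxy-6-(acetoxymethyl)-4,5-dibromo-2H-pyran-2-one | CC(=O)OCC1=C(Br)C(Br)=C(OC(C)=O)C(=O)O1 | intermediate
9 | 2-bromo-1,1-dimethoxyethane (bromoacetaldehyde dimethyl acetal) | COC(CBr)OC | starting material
10 | 2,2-dibromo-1,1-dimethoxyethane | COC(OC)C(Br)Br | intermediate
11 | 2-bromo-1,1-dimethoxyethene | COC(OC)=CBr | intermediate
12 | 4-acetoxy-1-(acetoxymethyl)-6,7,8-tribromo-5,5-dimethoxy-2-oxabicyclo[2.2.2]oct-7-en-3-one (racemic, both CHBr epimers) | CC(=O)OCC12OC(=O)C(OC(C)=O)(C(Br)=C1Br)C(OC)(OC)C2Br | intermediate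
13 | (4-acetoxy-2,3,6-tribromo-5,5-dimethoxycyclohexa-1,3-dien-1-yl)methyl acetate (racemic) | CC(=O)OCC1=C(Br)C(Br)=C(OC(C)=O)C(OC)(OC)C1Br | intermediate
14 | 4-acetoxy-2,5,6-tribromo-3-methoxybenzyl acetate | CC(=O)OCc1c(Br)c(OC)c(OC(C)=O)c(Br)c1Br | intermediate
15 | (2,5,6-tribromo-4-hydroxy-3-methoxyphenyl)methanol | COc1c(O)c(Br)c(Br)c(CO)c1Br | target

**Step count**

Total steps: 9. Longest linear sequence: 7 steps (steps 1 to 5, 8 and 9); steps 6 and 7 form the two-step side branch to the dienophile.

**Steps most likely to fail, with fallbacks**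

Step 8. The fully substituted diene and the trisubstituted, less nucleophilic bromo acetal may combine so slowly that addition-elimination of the acetal at the C4 bromide of the pyrone, C-acylation by the enol acetate or thermal decay of the acetal takes over. The fallback sets out from 8 and comes back to the route at 14.
- Pyrone 8 would be heated (PhMe, 110 °C) with commercial 1,1-dimethoxyethene (C=C(OC)OC), the unhindered and more nucleophilic partner for which this pyrone chemistry is established.
- The same regiochemistry should lead through the bridged lactone 4-acetoxy-1-(acetoxymethyl)-7,8-dibromo-5,5-dimethoxy-2-oxabicyclo[2.2.2]oct-7-en-3-one F1 and, after loss of CO2, the ketal (4-acetoxy-2,3-dibromo-5,5-dimethoxycyclohexa-1,3-dien-1-yl)methyl acetate F2.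
- Loss of methanol from the ketal should give 4-acetoxy-2,3-dibromo-5-methoxybenzyl acetate F3.
- Electrophilic bromination (Br2, NaOAc, AcOH, 50 °C) at the single ring CH of this arene, ortho to the methoxy group, should then give 14.

Step 4. The second bromination may be diverted: ipso attack at C4 or C6 of the enol, with over-oxidation to a bromo-dione, may outrun substitution at C5, or the reaction may stop after one bromine. The fallback sets out from 5 and comes back at 14, moving the last bromination to the arene.
- 5 would be brominated once (N-bromosuccinimide, 1.0 equiv, MeCN, 0 °C) to monobromide 6, which is isolated here.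
- Acetylation as in step 5 (Ac2O, iPr2NEt) should give (3-acetoxy-4-bromo-2-oxo-2H-pyran-6-yl)methyl acetate F4.
- Heating with 11 as in step 8 should pass through the lactone 4-acetoxy-1-(acetoxymethyl)-6,8-dibromo-5,5-dimethoxy-2-oxabicyclo[2.2.2]oct-7-en-3-one F5 and the ketal (4-acetoxy-3,6-dibromo-5,5-dimethoxycyclohexa-1,3-dien-1-yl)methyl acetate F6 to 4-acetoxy-2,5-dibromo-3-methoxybenzyl acetate F7.
- Its only free ring position, para to the methoxy group, would be brominated (Br2, FeBr3 cat., CH2Cl2, 40 °C) to give 14.

Step 6. HBr may demethylate the acetal to the aldehyde faster than the already deactivated bromo acetal is brominated a second time; in step 7, loss of methoxide from the CHBr2 carbanion could also compete with loss of HBr. The fallback sets out from 9 and comes back at 11, bypassing both steps through an orthoester.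
- 9 would be dehydrobrominated (KOtBu, tBuOH, 80 °C, distillation) to 1,1-dimethoxyethene F8.
- Methoxybromination (N-bromosuccinimide, MeOH, −20 °C) should give 2-bromo-1,1,1-trimethoxyethane F9.
- Dealcoholation of the orthoester with TMSOTf and iPr2NEt (CH2Cl2, −78 to 0 °C) should give 11.

**Further compounds**

F1 | step 8 | 4-acetoxy-1-(acetoxymethyl)-7,8-dibromo-5,5-dimethoxy-2-oxabicyclo[2.2.2]oct-7-en-3-one | CC(=O)OCC12OC(=O)C(OC(C)=O)(C(Br)=C1Br)C(OC)(OC)C2
F2 | step 8 | (4-acetoxy-2,3-dibromo-5,5-dimethoxycyclohexa-1,3-dien-1-yl)methyl acetate | CC(=O)OCC1=C(Br)C(Br)=C(OC(C)=O)C(OC)(OC)C1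
F3 | step 8 | 4-acetoxy-2,3-dibromo-5-methoxybenzyl acetate | CC(=O)OCc1cc(OC)c(OC(C)=O)c(Br)c1Br
F4 | step 4 | (3-acetoxy-4-bromo-2-oxo-2H-pyran-6-yl)methyl acetate | CC(=O)OCC1=CC(Br)=C(OC(C)=O)C(=O)O1
F5 | step 4 | 4-acetoxy-1-(acetoxymethyl)-6,8-dibromo-5,5-dimethoxy-2-oxabicyclo[2.2.2]oct-7-en-3-one | CC(=O)OCC12OC(=O)C(OC(C)=O)(C(Br)=C1)C(OC)(OC)C2Br
F6 | step 4 | (4-acetoxy-3,6-dibromo-5,5-dimethoxycyclohexa-1,3-dien-1-yl)methyl acetate | CC(=O)OCC1=CC(Br)=C(OC(C)=O)C(OC)(OC)C1Br
F7 | step 4 | 4-acetoxy-2,5-dibromo-3-methoxybenzyl acetate | CC(=O)OCc1cc(Br)c(OC(C)=O)c(OC)c1Br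
F8 | step 6 | 1,1-dimethoxyethene | C=C(OC)OC
F9 | step 6 | 2-bromo-1,1,1-trimethoxyethane | COC(CBr)(OC)OC
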